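**Plan**

- Cuts: first the B‑ring C1'–chromone C3 bond (Suzuki), then the side‑chain σ bond C2''–C3'' between the cis alkene and the allylic stereocentre (key step), then C3''–C4'' inside the chain fragment (lithiation–borylation). The pyranone ring is cut at O1–C2/C2–C3 back to an acetophenone.
- Forward: homoprenyl boronate 3 is homologated to the chiral secondary boronate 8, and 5‑chlorosalicylaldehyde gives E‑bromostyrene 12. Step 7 joins 8 and 12 and extrudes boron. The aryl chloride is then borylated, the separately made 3‑iodochromone 21 (the only ring built, by iodocyclisation of an enaminone) is attached, and both MOM groups are removed.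
- Stereochemistry: C3'' (R) is set by (−)‑sparteine‑controlled lithiation–borylation and carried with retention through a boron‑to‑carbon shift. The Z geometry arises by stereospecific inversion of an E‑alkenylboron (anti addition, then anti elimination).
- Enabling feature: C3'' is a secondary sp3 carbon (H, CH3, CH2) bonded directly to C2'' of a cis CH=CH whose other carbon C1'' sits on C3' of the B ring, ortho to O4'. This is the imprint of a secondary alkyl group that has migrated from boron onto an E‑alkenyl carbon, so one boron atom can carry the stereocentre and deliver the Z bond.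

Key step: step 7

Remark: the target is read as the (3''R) enantiomer with a Z C1''=C2'' bond (side chain numbered from the arene, B ring primed); O‑ethyl N,N‑diisopropylcarbamate is prepared in step 2 and not assumed to be on sale.

**Route**

Step 1
Reactants: 1 5‑bromo‑2‑methylpent‑2‑ene
Product: 3 4,4,5,5‑tetramethyl‑2‑(4‑methylpent‑3‑en‑1‑yl)‑1,3,2‑dioxaborolane, via homoprenylmagnesium bromide 2 (not isolated)
Conditions: Mg, I2 (cat.), THF, rt to 40 °C; then i‑PrOBpin, −78 °C to rt; aq. HCl work‑up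
Reagents that add atoms: 2‑isopropoxy‑4,4,5,5‑tetramethyl‑1,3,2‑dioxaborolane CC(C)OB1OC(C)(C)C(C)(C)O1
Why: Grignard formation from a primary homoallylic bromide followed by trapping with an electrophilic borate ester (Grignard borylation) is a standard entry to primary alkyl pinacol boronates.

Step 2
Reactants: 4 ethanol
Product: 5 O‑ethyl N,N‑diisopropylcarbamate
Conditions: i‑Pr2NCOCl, Et3N, EtOH (excess), CH2Cl2, reflux
Reagents that add atoms: N,N‑diisopropylcarbamoyl chloride CC(C)N(C(C)C)C(Cl)=O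
Why: O‑carbamoylation of a primary alcohol by a carbamoyl chloride installs the group that later directs the lithiation and serves as leaving group.

Step 3
Reactants: 5 O‑ethyl N,N‑diisopropylcarbamate; 3 4,4,5,5‑tetramethyl‑2‑(4‑methylpent‑3‑en‑1‑yl)‑1,3,2‑dioxaborolane
Product: 8 (R)‑4,4,5,5‑tetramethyl‑2‑(6‑methylhept‑5‑en‑2‑yl)‑1,3,2‑dioxaborolane, via lithiated carbamate 6 (not isolated), via boronate complex 7 (not isolated)
Conditions: s‑BuLi, (−)‑sparteine, Et2O, −78 °C, 5 h; then 3, −78 °C, 1 h; then MgBr2·OEt2, reflux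
Reagents that add atoms: none
Why: Lithiation–borylation: (−)‑sparteine‑directed removal of the pro‑S proton should give configurationally stable (S)‑6, which is borylated with retention and then undergoes a magnesium‑assisted 1,2‑metallate rearrangement of the homoprenyl group with inversion at carbon, so the (R) centre is set under reagent control.

Step 4
Reactants: 9 5‑chloro‑2‑hydroxybenzaldehyde
Product: 10 5‑chloro‑2‑(methoxymethoxy)benzaldehyde
Conditions: MOMCl, i‑Pr2NEt, CH2Cl2, 0 °C to rt
Reagents that add atoms: chloromethyl methyl ether COCCl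
Why: O‑alkylation of the phenol (MOM protection) masks the acidic OH for the organolithium chemistry of step 7 and prevents coumarin formation in step 5.

Step 5
Reactants: 10 5‑chloro‑2‑(methoxymethoxy)benzaldehyde
Product: 11 (E)‑3‑[5‑chloro‑2‑(methoxymethoxy)phenyl]prop‑2‑enoic acid
Conditions: malonic acid, pyridine, piperidine (cat.), 90 °C; cold dilute acid work‑up
Reagents that add atoms: malonic acid OC(=O)CC(O)=O
Why: Knoevenagel–Doebner condensation with decarboxylation should give the thermodynamically favoured E acid, and crystallisation should secure geometric purity.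

Step 6
Reactants: 11 (E)‑3‑[5‑chloro‑2‑(methoxymethoxy)phenyl]prop‑2‑enoic acid
Product: 12 2‑[(E)‑2‑bromoethenyl]‑4‑chloro‑1‑(methoxymethoxy)benzene
Conditions: NBS, Et3N (cat.), CH2Cl2, rt
Reagents that add atoms: N‑bromosuccinimide O=C1CCC(=O)N1Br
Why: Amine‑catalysed Hunsdiecker‑type bromodecarboxylation of an electron‑rich cinnamic acid proceeds by bromination of the carboxylate‑activated alkene and loss of CO2 and should give the E bromide stereoselectively.

Step 7
Reactants: 12 2‑[(E)‑2‑bromoethenyl]‑4‑chloro‑1‑(methoxymethoxy)benzene; 8 (R)‑4,4,5,5‑tetramethyl‑2‑(6‑methylhept‑5‑en‑2‑yl)‑1,3,2‑dioxaborolane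
Product: 16 4‑chloro‑2‑[(1Z,3R)‑3,7‑dimethylocta‑1,6‑dien‑1‑yl]‑1‑(methoxymethoxy)benzene, via alkenyllithium 13 (not isolated), via alkenylboronate complex 14 (not isolated), via β‑iodoalkylboronic ester 15 (not isolated)
Conditions: 12 (1.3 equiv), t‑BuLi (2.6 equiv), THF, −78 °C; then 8 (1.0 equiv), −78 °C; then I2 in THF, −78 °C; then NaOMe/MeOH, −78 to 0 °C; aq. Na2S2O3
Reagents that add atoms: none
Why: Zweifel olefination: bromine–lithium exchange with retention gives E‑alkenyllithium 13, which adds to the vacant boron orbital of 8 to give boronate 14; iodine then attacks the alkenyl carbon remote from boron (C1''), and the secondary alkyl group shifts from boron to C2'' anti to the new C–I bond to give 15 (both alkene faces react and the two diastereomers converge). Methoxide then adds to boron, and boron and iodide leave anti‑periplanar, so two anti events turn the E‑alkenyl unit into the Z alkene. The closest known reaction type is the iodine/methoxide coupling of enantioenriched secondary pinacol boronic esters with E‑alkenyllithiums. No ring is closed and no new stereocentre is formed: C3'' keeps the configuration set in step 3 because a 1,2‑metallate shift is retentive at the migrating carbon, and the alkene geometry is fixed by the stereospecific anti addition/anti elimination pair. The step needs chemoselective iodination of the boronate alkene in the presence of the trisubstituted alkene and the arene, which the anionic boron should secure at −78 °C; it also needs 15 not to ionise at its benzylic C–I bond before elimination, which low temperature, immediate methoxide addition and the inductively destabilising meta chlorine favour.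

Step 8
Reactants: 16 4‑chloro‑2‑[(1Z,3R)‑3,7‑dimethylocta‑1,6‑dien‑1‑yl]‑1‑(methoxymethoxy)benzene
Product: 17 2‑{3‑[(1Z,3R)‑3,7‑dimethylocta‑1,6‑dien‑1‑yl]‑4‑(methoxymethoxy)phenyl}‑4,4,5,5‑tetramethyl‑1,3,2‑dioxaborolane
Conditions: B2pin2, Pd2(dba)3 (cat.), XPhos (cat.), KOAc, 1,4‑dioxane, 100 °C
Reagents that add atoms: bis(pinacolato)diboron CC1(C)OB(OC1(C)C)B1OC(C)(C)C(C)(C)O1
Why: Miyaura borylation of an aryl chloride with a bulky biarylphosphine ligand is well precedented, the weak acetate base leaves the MOM ether alone, and the alkenyl group sits meta to the C–Cl bond so no intramolecular Heck pathway exists.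

Step 9
Reactants: 18 1‑(2,4‑dihydroxyphenyl)ethan‑1‑one
Product: 19 1‑[2‑hydroxy‑4‑(methoxymethoxy)phenyl]ethan‑1‑one
Conditions: MOMCl (1.05 equiv), K2CO3, acetone, rt
Reagents that add atoms: chloromethyl methyl ether COCCl
Why: The 2‑OH is hydrogen‑bonded to the ketone, so O‑alkylation (MOM protection) should take place selectively at the free 4‑OH.

Step 10
Reactants: 19 1‑[2‑hydroxy‑4‑(methoxymethoxy)phenyl]ethan‑1‑one
Product: 21 3‑iodo‑7‑(methoxymethoxy)‑4H‑chromen‑4‑one, via enaminone 20 (not isolated)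
Conditions: DMF‑DMA, 95 °C; concentrate; then I2, pyridine, CHCl3, rt
Reagents that add atoms: N,N‑dimethylformamide dimethyl acetal COC(OC)N(C)C; iodine II
Why: Condensation with the amide acetal gives the enaminone, and iodine then triggers the known iodocyclisation (α‑iodination, attack of the phenol oxygen on the iminium carbon, loss of dimethylamine) to the 3‑iodochromone.

Step 11
Reactants: 17 2‑{3‑[(1Z,3R)‑3,7‑dimethylocta‑1,6‑dien‑1‑yl]‑4‑(methoxymethoxy)phenyl}‑4,4,5,5‑tetramethyl‑1,3,2‑dioxaborolane; 21 3‑iodo‑7‑(methoxymethoxy)‑4H‑chromen‑4‑one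
Product: 22 3‑{3‑[(1Z,3R)‑3,7‑dimethylocta‑1,6‑dien‑1‑yl]‑4‑(methoxymethoxy)phenyl}‑7‑(methoxymethoxy)‑4H‑chromen‑4‑one
Conditions: Pd(dppf)Cl2 (cat.), K2CO3, 1,4‑dioxane/H2O, 70 °C
Reagents that add atoms: none
Why: Suzuki–Miyaura coupling of 3‑iodochromones with aryl boronates is the standard isoflavone assembly, and mild carbonate at moderate temperature should spare the base‑sensitive pyranone and leave the Z alkene and stereocentre untouched.

Step 12
Reactants: 22 3‑{3‑[(1Z,3R)‑3,7‑dimethylocta‑1,6‑dien‑1‑yl]‑4‑(methoxymethoxy)phenyl}‑7‑(methoxymethoxy)‑4H‑chromen‑4‑one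
Product: 23 7‑hydroxy‑3‑{4‑hydroxy‑3‑[(1Z,3R)‑3,7‑dimethylocta‑1,6‑dien‑1‑yl]phenyl}‑4H‑chromen‑4‑one
Conditions: conc. HCl (cat., ca. 0.5 M), MeOH/THF, rt to 40 °C; NaHCO3 quench
Reagents that add atoms: none
Why: Acid‑catalysed acetal exchange with methanol (MOM deprotection) should free both phenols, and at this acidity and temperature the Z‑styrene, the remote trisubstituted alkene and the chromone are expected to persist, with no stereocentre involved.

**Compound list**

1 | 5‑bromo‑2‑methylpent‑2‑ene | CC(C)=CCCBr | starting material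
2 | (4‑methylpent‑3‑en‑1‑yl)magnesium bromide | CC(C)=CCC[Mg]Br | intermediate
3 | 4,4,5,5‑tetramethyl‑2‑(4‑methylpent‑3‑en‑1‑yl)‑1,3,2‑dioxaborolane | CC(C)=CCCB1OC(C)(C)C(C)(C)O1 | intermediate
4 | ethanol | CCO | starting material
5 | O‑ethyl N,N‑diisopropylcarbamate | CCOC(=O)N(C(C)C)C(C)C | intermediate
6 | (S)‑1‑lithioethyl N,N‑diisopropylcarbamate, (−)‑sparteine complex (ligand not drawn) | C[C@H]([Li])OC(=O)N(C(C)C)C(C)C | intermediate
7 | lithium (S)‑{1‑[(diisopropylcarbamoyl)oxy]ethyl}(4‑methylpent‑3‑en‑1‑yl)(pinacolato)borate | C[C@@H](OC(=O)N(C(C)C)C(C)C)[B-]1(CCC=C(C)C)OC(C)(C)C(C)(C)O1.[Li+] | intermediate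
8 | (R)‑4,4,5,5‑tetramethyl‑2‑(6‑methylhept‑5‑en‑2‑yl)‑1,3,2‑dioxaborolane | CC(C)=CCC[C@@H](C)B1OC(C)(C)C(C)(C)O1 | intermediate
9 | 5‑chloro‑2‑hydroxybenzaldehyde | O=Cc1cc(Cl)ccc1O | starting material
10 | 5‑chloro‑2‑(methoxymethoxy)benzaldehyde | COCOc1ccc(Cl)cc1C=O | intermediate
11 | (E)‑3‑[5‑chloro‑2‑(methoxymethoxy)phenyl]prop‑2‑enoic acid | COCOc1ccc(Cl)cc1/C=C/C(=O)O | intermediate
12 | 2‑[(E)‑2‑bromoethenyl]‑4‑chloro‑1‑(methoxymethoxy)benzene | COCOc1ccc(Cl)cc1/C=C/Br | intermediate
13 | {(E)‑2‑[5‑chloro‑2‑(methoxymethoxy)phenyl]ethenyl}lithium | COCOc1ccc(Cl)cc1/C=C/[Li] | intermediate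
14 | lithium {(E)‑2‑[5‑chloro‑2‑(methoxymethoxy)phenyl]ethenyl}[(R)‑6‑methylhept‑5‑en‑2‑yl](pinacolato)borate | COCOc1ccc(Cl)cc1/C=C/[B-]1([C@H](C)CCC=C(C)C)OC(C)(C)C(C)(C)O1.[Li+] | intermediate
15 | 2‑{(1R,2S,3R)‑1‑[5‑chloro‑2‑(methoxymethoxy)phenyl]‑1‑iodo‑3,7‑dimethyloct‑6‑en‑2‑yl}‑4,4,5,5‑tetramethyl‑1,3,2‑dioxaborolane (shown; the (1S,2R,3R) diastereomer from the other alkene face forms alongside and gives the same alkene) | COCOc1ccc(Cl)cc1[C@H](I)[C@H]([C@H](C)CCC=C(C)C)B1OC(C)(C)C(C)(C)O1 | intermediate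
16 | 4‑chloro‑2‑[(1Z,3R)‑3,7‑dimethylocta‑1,6‑dien‑1‑yl]‑1‑(methoxymethoxy)benzene | CC(C)=CCC[C@@H](C)/C=C\c1cc(Cl)ccc1OCOC | intermediate
17 | 2‑{3‑[(1Z,3R)‑3,7‑dimethylocta‑1,6‑dien‑1‑yl]‑4‑(methoxymethoxy)phenyl}‑4,4,5,5‑tetramethyl‑1,3,2‑dioxaborolane | CC(C)=CCC[C@@H](C)/C=C\c1cc(B2OC(C)(C)C(C)(C)O2)ccc1OCOC | intermediate
18 | 1‑(2,4‑dihydroxyphenyl)ethan‑1‑one | CC(=O)c1ccc(O)cc1O | starting material
19 | 1‑[2‑hydroxy‑4‑(methoxymethoxy)phenyl]ethan‑1‑one | CC(=O)c1ccc(OCOC)cc1O | intermediate
20 | (E)‑3‑(dimethylamino)‑1‑[2‑hydroxy‑4‑(methoxymethoxy)phenyl]prop‑2‑en‑1‑one | CN(C)/C=C/C(=O)c1ccc(OCOC)cc1O | intermediate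
21 | 3‑iodo‑7‑(methoxymethoxy)‑4H‑chromen‑4‑one | COCOc1ccc2c(c1)occ(I)c2=O | intermediate
22 | 3‑{3‑[(1Z,3R)‑3,7‑dimethylocta‑1,6‑dien‑1‑yl]‑4‑(methoxymethoxy)phenyl}‑7‑(methoxymethoxy)‑4H‑chromen‑4‑one | CC(C)=CCC[C@@H](C)/C=C\c1cc(-c2coc3cc(OCOC)ccc3c2=O)ccc1OCOC | intermediate
23 | 7‑hydroxy‑3‑{4‑hydroxy‑3‑[(1Z,3R)‑3,7‑dimethylocta‑1,6‑dien‑1‑yl]phenyl}‑4H‑chromen‑4‑one | CC(C)=CCC[C@@H](C)/C=C\c1cc(-c2coc3cc(O)ccc3c2=O)ccc1O | target

**Count**

Total step count: 12. Longest linear sequence: 7 steps (steps 4, 5, 6, 7, 8, 11, 12).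

**Steps most likely to fail**

Step 7. The β‑iodoalkylboronic ester carries its iodide on a benzylic carbon flanked by an ortho alkoxy group. If it ionises before the anti elimination, the stereospecificity leaks and E alkene forms. The fallback reverses the roles so that the aryl group migrates and iodine ends up on a non‑benzylic carbon. It sets out from 8, which is vinylated by the same iodine/methoxide olefination with vinyllithium to give (R)‑3,7‑dimethylocta‑1,6‑diene F1. Cross‑metathesis of the terminal alkene with vinylboronic acid pinacol ester (Hoveyda–Grubbs II catalyst, CH2Cl2, 40 °C) should give 2‑[(1E,3R)‑3,7‑dimethylocta‑1,6‑dien‑1‑yl]‑4,4,5,5‑tetramethyl‑1,3,2‑dioxaborolane F2. Commercial 2‑bromo‑4‑chlorophenol is protected (MOMCl, i‑Pr2NEt) as 2‑bromo‑4‑chloro‑1‑(methoxymethoxy)benzene F3. Bromine–lithium exchange on the aryl bromide (n‑BuLi, THF, −78 °C), addition to the alkenyl boronate, then I2 and NaOMe, should shift the aryl group to C1'' and eliminate anti, returning to the route at 16.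

Step 12. Protic acid may protonate the electron‑rich Z‑styrene (Z to E isomerisation or addition of methanol) or the trisubstituted alkene before both acetals are gone. The fallback avoids protic acid: from 22, TESOTf/2,2'‑bipyridyl (CH2Cl2, 0 °C) converts the aryl MOM ethers into aryl silyl ethers, giving 3‑{3‑[(1Z,3R)‑3,7‑dimethylocta‑1,6‑dien‑1‑yl]‑4‑(triethylsilyloxy)phenyl}‑7‑(triethylsilyloxy)‑4H‑chromen‑4‑one F4. Fluoride (TBAF buffered with AcOH, THF, 0 °C) then frees both phenols and returns to the route at 23.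

Step 6. Bromination of the activated ring or incomplete E control would contaminate 12, and any Z bromide is translated into E alkene in step 7. The fallback fixes the geometry mechanistically: from 10, homologation with the Ohira–Bestmann reagent (K2CO3, MeOH) gives 4‑chloro‑2‑ethynyl‑1‑(methoxymethoxy)benzene F5. Syn hydrozirconation with Schwartz reagent followed by iodine should give 4‑chloro‑2‑[(E)‑2‑iodoethenyl]‑1‑(methoxymethoxy)benzene F6. Iodine–lithium exchange (t‑BuLi, −78 °C) then returns to the route at 13.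

**Further compounds**

F1 | step 7 | (R)‑3,7‑dimethylocta‑1,6‑diene | CC(C)=CCC[C@@H](C)C=C
F2 | step 7 | 2‑[(1E,3R)‑3,7‑dimethylocta‑1,6‑dien‑1‑yl]‑4,4,5,5‑tetramethyl‑1,3,2‑dioxaborolane | CC(C)=CCC[C@@H](C)/C=C/B1OC(C)(C)C(C)(C)O1
F3 | step 7 | 2‑bromo‑4‑chloro‑1‑(methoxymethoxy)benzene | COCOc1ccc(Cl)cc1Br
F4 | step 12 | 3‑{3‑[(1Z,3R)‑3,7‑dimethylocta‑1,6‑dien‑1‑yl]‑4‑(triethylsilyloxy)phenyl}‑7‑(triethylsilyloxy)‑4H‑chromen‑4‑one | CC(C)=CCC[C@@H](C)/C=C\c1cc(-c2coc3cc(O[Si](CC)(CC)CC)ccc3c2=O)ccc1O[Si](CC)(CC)CC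
F5 | step 6 | 4‑chloro‑2‑ethynyl‑1‑(methoxymethoxy)benzene | COCOc1ccc(Cl)cc1C#C
F6 | step 6 | 4‑chloro‑2‑[(E)‑2‑iodoethenyl]‑1‑(methoxymethoxy)benzene | COCOc1ccc(Cl)cc1/C=C/I
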